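The runs were computed for an exercise; noise was put on by code.

For the 5 questions I start from two amounts, the reagent charged and the starting material charged. The proposed cycle takes up one reagent for each target it releases, and reagent is charged at less than starting material, so reagent is the limiting reagent.

all flasks: free catalyst 2.5 mM

| charge | starting material | reagent | protic impurity | remark | time |
|---|---|---|---|---|---|
| amber | 0.050 M | 0.030 M | 0.050 M | run made earlier |  |
| ochre | 0.050 M | 0.030 M | 0.025 M | run made earlier |  |
| green | 0.050 M | 0.030 M | 0.10 M | run made earlier |  |
| zeta | 0.050 M | 0.0300 M | 0.0500 M | everything together in a closed stirred flask, run for 40 min | 40 min |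
| epsilon | 0.050 M | 0.0300 M | 0.0500 M | a tube with plug flow, the mixed feed as stated, residence time 40 min | 40 min |
| theta | 0.050 M (fed, over 32.0 min) | 0.0300 M | 0.0500 M | a stirred flask in which starting material is dosed at a steady rate over 32.0 min without added volume, worked up at 40 min | 40 min |
| gamma | 0.050 M | 0.0300 M | 0.0500 M | a single well-mixed tank run continuously and read at steady state, 40 min in it on average |  |

| run | time / min | target / % | starting material / % |
|---|---|---|---|
| amber | 4.00 | 50 | 22 |
| amber | 10.0 | 60 | 5 |
| amber | 20.0 | 62 | 3 |
| amber | 30.0 | 61 | 3 |
| amber | 40.0 | 63 | 0 |
| ochre | 8.00 | 59 | 19 |
| ochre | 15.0 | 62 | 11 |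
| ochre | 25.0 | 61 | 11 |
| ochre | 30.0 | 57 | 10 |
| ochre | 40.0 | 57 | 5 |
| green | 3.00 | 43 | 15 |
| green | 6.00 | 59 | 1 |
| green | 12.0 | 59 | 1 |
| green | 20.0 | 58 | 0 |
| green | 40.0 | 61 | 1 |

(standard deviation of a reading: 1.5 percentage points)

* the set-up with the highest amount of target at the outlet or at the end, in percent of the starting material put in ("none" if the first two lie within 2 percentage points) (zeta / epsilon / theta / gamma / none)
* amount of target at the outlet or at the end, in percent of the starting material put in, zeta
* amount of target at the outlet or at the end, in percent of the starting material put in, epsilon
* amount of target at the outlet or at the end, in percent of the starting material put in, theta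
* amount of target at the outlet or at the end, in percent of the starting material put in, gamma

- the stated concentrations are those of everything mixed, before any reaction; amounts are the same in each set-up
- steps that have been proposed: starting material + free catalyst -> catalyst intermediate A; reagent + catalyst intermediate A <-> catalyst intermediate B; catalyst intermediate B -> by-product + catalyst intermediate C; catalyst intermediate C -> free catalyst + target; starting material + protic impurity -> quenched substrate
- the feed brings no volume worth counting
- the earlier runs were made in a closed, stirred flask

I set the two amounts against each other:

Y = reagent charged / starting material charged = 0.0300 M / 0.050 M = 60.0 %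

I call Y the reagent ceiling, the target that the charged reagent can give, in percent of the starting material charged. The earlier runs show a plateau near it: as protic impurity goes from 0.025 M in the ochre run to 0.10 M in the green run, the last target readings are 57 % for ochre, 63 % for amber and 61 % for green, each with a scatter of 1.5 percentage points.

The charge is the same in zeta, epsilon, theta and gamma, so I hold each against Y. I put zeta, epsilon and theta at Y. The outlet of the gamma tank carries whatever reagent stands in the tank, and that amount comes off Y.

The forecast gives 60 % for zeta, 60 % for epsilon, 60 % for theta and 57 % for gamma, which is lower than Y, with best set-up none; its ground is “That is the reagent limit”.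

The flasks give 60.0 % for zeta, 60.0 % for epsilon, 60.0 % for theta and 57.4 % for gamma, with best set-up none.

    starting material + free catalyst → catalyst intermediate A (k = 130 L mol⁻¹ s⁻¹)
    reagent + catalyst intermediate A ⇌ catalyst intermediate B (K = 20.0 L mol⁻¹, k = 48.0 L mol⁻¹ s⁻¹)
    catalyst intermediate B → by-product + catalyst intermediate C (k = 0.220 s⁻¹)
    catalyst intermediate C → free catalyst + target (k = 0.730 s⁻¹)
    starting material + protic impurity → quenched substrate (k = 0.0460 L mol⁻¹ s⁻¹)

Zeta ends on the ceiling 60.0 %, and the running short of reagent is the main reason: with that shortage taken away, zeta gives 80.0 %. I use the same ceiling for gamma by taking the reagent standing in the tank, 0.00124 M, off the charge, with any reagent held on the catalyst not counted: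

Y for gamma = (0.0300 M − 0.00124 M) / 0.050 M = 57.5 %

The gamma tank gives 57.4 %.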